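**Retrosynthetic overview**
1. Evelynin ⇒ 1-(3,4-dimethoxyphenyl)-3-(2,3,4,6-tetramethoxyphenyl)propan-1-one. The quinone (ring B) is unmasked last, by oxidative demethylation of the only para-related OMe pair.
2. Dihydrochalcone ⇒ (E)-chalcone, by hydrogenation of the C=C bond.
3. Chalcone ⇒ 2,3,4,6-tetramethoxybenzaldehyde + 3,4-dimethoxyacetophenone. The key C–C bond comes from an intermolecular Claisen–Schmidt aldol condensation.
4. Aldehyde ⇒ 1,2,3,5-tetramethoxybenzene (Vilsmeier–Haack) ⇒ 3,4,5-trimethoxyphenol (O-methylation).
5. Ring order: no ring is built. Rings A and B are both bought as benzene rings, and ring B changes oxidation level only in the final step.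

Assumption: the SMILES has no stereocentre and no stereogenic double bond, so evelynin is achiral and needs no asymmetric step. The only stereo-elements on the route are the transient carbinol of 6 and the E-alkene of 7, and both are erased.

**Step 1**
Reactants: 1 3,4,5-trimethoxyphenol
Product: 2 1,2,3,5-tetramethoxybenzene
Conditions: MeI (1.5 equiv), K2CO3 (2 equiv), acetone, reflux, 12 h
Reagents that add atoms: iodomethane, CI
Why: This is a Williamson ether synthesis in which the phenoxide, the only acidic and nucleophilic site, is methylated cleanly by SN2, and no stereocentre is formed.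

**Step 2**
Reactants: 2 1,2,3,5-tetramethoxybenzene
Product: 4 2,3,4,6-tetramethoxybenzaldehyde, via aryl iminium chloride 3 (not isolated)
Conditions: POCl3 (1.5 equiv), DMF, 0 °C to rt, 3 h; then ice, aq NaOH
Reagents that add atoms: N,N-dimethylformamide, CN(C)C=O (formyl carbon); water, O (carbonyl oxygen, delivered in the aqueous NaOH quench)
Why: In this Vilsmeier–Haack formylation the two free positions of the very electron-rich arene are equivalent by symmetry, so one regioisomer forms, and the deactivated product does not react a second time.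

**Step 3**
Reactants: 4 2,3,4,6-tetramethoxybenzaldehyde; 5 3,4-dimethoxyacetophenone
Product: 7 (E)-1-(3,4-dimethoxyphenyl)-3-(2,3,4,6-tetramethoxyphenyl)prop-2-en-1-one, via aldol adduct 6 (not isolated)
Conditions: KOH (50% aq, 3 equiv), EtOH, rt, 24–48 h
Reagents that add atoms: none
Why: In this Claisen–Schmidt crossed aldol condensation the methyl ketone is the only enolisable partner and the aldehyde the only good electrophile, and E1cB loss of water from racemic 6 removes its carbinol centre and gives the thermodynamically preferred E-enone, which usually crystallises out.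

**Step 4**
Reactants: 7 (E)-1-(3,4-dimethoxyphenyl)-3-(2,3,4,6-tetramethoxyphenyl)prop-2-en-1-one
Product: 8 1-(3,4-dimethoxyphenyl)-3-(2,3,4,6-tetramethoxyphenyl)propan-1-one
Conditions: H2 (1 atm), 10% Pd/C, Ph2S (1 mol%), EtOAc, rt
Reagents that add atoms: none
Why: In this chemoselective heterogeneous catalytic hydrogenation the conjugated disubstituted alkene is saturated much faster than the electron-rich aryl ketone, the Ph2S poison suppresses carbonyl reduction and benzylic hydrogenolysis, and no stereocentre is formed.

**Step 5**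
Reactants: 8 1-(3,4-dimethoxyphenyl)-3-(2,3,4,6-tetramethoxyphenyl)propan-1-one
Product: 9 evelynin, 2,6-dimethoxy-3-[3-(3,4-dimethoxyphenyl)-3-oxopropyl]cyclohexa-2,5-diene-1,4-dione
Conditions: (NH4)2Ce(NO3)6 (2.5 equiv) in H2O added dropwise to 8 in MeCN, 0 °C, 30 min
Reagents that add atoms: water, O (both new carbonyl oxygens)
Why: In this oxidative demethylation, tetravalent cerium takes electrons only from the tetramethoxy ring B because ring A is deactivated by its acyl group, and water attacks the single para-related OMe pair (C-3 and C-6 of the arene) to give only the 2,6-dimethoxy-1,4-quinone, with no stereocentre involved.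

**Compound list**
1 | 3,4,5-trimethoxyphenol | COc1cc(O)cc(OC)c1OC | starting material
2 | 1,2,3,5-tetramethoxybenzene | COc1cc(OC)c(OC)c(OC)c1 | intermediate
3 | N,N-dimethyl-1-(2,3,4,6-tetramethoxyphenyl)methaniminium chloride (not isolated) | COc1cc(OC)c(C=[N+](C)C)c(OC)c1OC.[Cl-] | intermediate
4 | 2,3,4,6-tetramethoxybenzaldehyde | COc1cc(OC)c(C=O)c(OC)c1OC | intermediate
5 | 3,4-dimethoxyacetophenone | CC(=O)c1ccc(OC)c(OC)c1 | starting material
6 | racemic 1-(3,4-dimethoxyphenyl)-3-hydroxy-3-(2,3,4,6-tetramethoxyphenyl)propan-1-one (not isolated) | COc1ccc(cc1OC)C(=O)CC(O)c1c(OC)cc(OC)c(OC)c1OC | intermediate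
7 | (E)-1-(3,4-dimethoxyphenyl)-3-(2,3,4,6-tetramethoxyphenyl)prop-2-en-1-one | COc1ccc(cc1OC)C(=O)/C=C/c1c(OC)cc(OC)c(OC)c1OC | intermediate
8 | 1-(3,4-dimethoxyphenyl)-3-(2,3,4,6-tetramethoxyphenyl)propan-1-one | COc1ccc(cc1OC)C(=O)CCc1c(OC)cc(OC)c(OC)c1OC | intermediate
9 | evelynin (achiral) | COC1=CC(=O)C(CCC(=O)c2ccc(OC)c(OC)c2)=C(OC)C1=O | target

**Total step count:** 5
**Longest linear sequence:** 5 steps (1 → 2 → 4 → 7 → 8 → 9). Compound 5 is bought and enters at step 3.

**Three steps most likely to fail**

**Step 5.** The risks are over-oxidation, oxidative coupling to a biquinone, and partial attack of the one-electron oxidant elsewhere.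
- The fallback sets out from 1, uses 5 again, and comes back at 9.
- The oxygen that becomes the quinone carbonyl next to the side chain is carried as a benzyl ether instead of a methyl ether. The last step then becomes a mild, metal-free two-electron oxidation of a free p-methoxyphenol.
- 1 is benzylated (BnBr, K2CO3, DMF, rt) to 5-(benzyloxy)-1,2,3-trimethoxybenzene F1.
- POCl3/DMF attacks one of the two equivalent free positions. It passes through the benzyloxy aryl iminium chloride F2 and gives, after aqueous NaOH, 6-(benzyloxy)-2,3,4-trimethoxybenzaldehyde F3.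
- KOH/EtOH condensation with 5 runs through the benzyloxy aldol adduct F4 to the (E)-benzyloxy chalcone F5.
- H2, 10% Pd/C, EtOAc (no Ph2S) saturates the alkene and cleaves the benzyl ether in one operation. This gives 1-(3,4-dimethoxyphenyl)-3-(6-hydroxy-2,3,4-trimethoxyphenyl)propan-1-one F6.
- The trivalent iodine reagent PhI(OAc)2 (1.1 equiv, MeCN–H2O, 0 °C) oxidises F6. Water attacks para to the phenol, methanol is lost, and 9 results.

**Step 4.** The risk is over-reduction of the aryl ketone, or a stalled hydrogenation on the poisoned catalyst.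
- The fallback sets out from 7 and comes back at 8.
- Instead of stopping at the ketone, the sequence reduces through and re-oxidises.
- 7 is hydrogenated without poison (H2, 10% Pd/C, EtOAc).
- The crude ketone/alcohol mixture is converged with NaBH4 (MeOH, 0 °C) on racemic 1-(3,4-dimethoxyphenyl)-3-(2,3,4,6-tetramethoxyphenyl)propan-1-ol F7.
- This activated benzylic alcohol is oxidised back with MnO2 (CH2Cl2, rt) to 8. Its stereocentre disappears again.

**Step 3.** The risks are slow, reversible addition to a doubly ortho-substituted, electron-rich aldehyde, and Michael addition of a second enolate to 7.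
- The fallback sets out from 5 (together with 4) and comes back at 7.
- The equilibrium condensation is replaced by a directed aldol addition and a separate elimination.
- 5 is fully deprotonated with LiN(iPr)2 (THF, −78 °C) to lithium 1-(3,4-dimethoxyphenyl)ethenolate F8.
- 4 is added, and a cold aqueous NH4Cl quench allows 6 to be isolated.
- 6 is then dehydrated under acid catalysis (cat. p-TsOH, toluene, 50 °C). This is an easy E1 process because the carbinol carbon is benzylic to the tetramethoxyphenyl ring, and it gives 7.

**Further compounds**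
F1 | step 5 | 5-(benzyloxy)-1,2,3-trimethoxybenzene | COc1cc(OCc2ccccc2)cc(OC)c1OC
F2 | step 5 | 1-[6-(benzyloxy)-2,3,4-trimethoxyphenyl]-N,N-dimethylmethaniminium chloride | COc1cc(OCc2ccccc2)c(C=[N+](C)C)c(OC)c1OC.[Cl-]
F3 | step 5 | 6-(benzyloxy)-2,3,4-trimethoxybenzaldehyde | COc1cc(OCc2ccccc2)c(C=O)c(OC)c1OC
F4 | step 5 | racemic 3-[6-(benzyloxy)-2,3,4-trimethoxyphenyl]-1-(3,4-dimethoxyphenyl)-3-hydroxypropan-1-one | COc1ccc(cc1OC)C(=O)CC(O)c1c(OCc2ccccc2)cc(OC)c(OC)c1OC
F5 | step 5 | (E)-3-[6-(benzyloxy)-2,3,4-trimethoxyphenyl]-1-(3,4-dimethoxyphenyl)prop-2-en-1-one | COc1ccc(cc1OC)C(=O)/C=C/c1c(OCc2ccccc2)cc(OC)c(OC)c1OC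
F6 | step 5 | 1-(3,4-dimethoxyphenyl)-3-(6-hydroxy-2,3,4-trimethoxyphenyl)propan-1-one | COc1ccc(cc1OC)C(=O)CCc1c(O)cc(OC)c(OC)c1OC
F7 | step 4 | racemic 1-(3,4-dimethoxyphenyl)-3-(2,3,4,6-tetramethoxyphenyl)propan-1-ol | COc1ccc(cc1OC)C(O)CCc1c(OC)cc(OC)c(OC)c1OC
F8 | step 3 | lithium 1-(3,4-dimethoxyphenyl)ethenolate | [Li+].[O-]C(=C)c1ccc(OC)c(OC)c1
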